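- The easiest step is a split by charge, taken as an assumption: if substrate goes to target and other conformer to isomer of the product, the first guess for the share of target (the selectivity) is c(substrate)/(c(substrate)+c(other conformer)). For the one charge of Friday's, Monday's and Sunday's flasks this split gives 80.0%.

| flask | substrate | other conformer | catalyst | temperature | remark | time |
|---|---|---|---|---|---|---|
| epsilon | 0.025 M | 0.0125 M | 0.22 mM | 20 °C | run made earlier |  |
| gamma | 0.10 M | 0.0125 M | 0.22 mM | 31 °C | run made earlier |  |
| Friday's | 0.050 M | 0.0125 M | 0.22 mM | 35 °C |  | 4.0 d |
| Monday's | 0.050 M | 0.0125 M | 0.22 mM | 15 °C |  | 4.0 d |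
| Sunday's | 0.050 M | 0.0125 M | 0.22 mM |  | at 35 °C until 30 h, from then on at 15 °C | 4.0 d |

| run | time / d | target / % | isomer of the product / % |
|---|---|---|---|
| epsilon | 0.500 | 36 | 30 |
| epsilon | 0.833 | 48 | 31 |
| epsilon | 1.25 | 54 | 34 |
| epsilon | 1.67 | 60 | 38 |
| epsilon | 2.50 | 59 | 38 |
| epsilon | 4.00 | 61 | 36 |
| epsilon | 6.00 | 61 | 40 |
| gamma | 0.250 | 39 | 15 |
| gamma | 0.417 | 48 | 19 |
| gamma | 0.625 | 66 | 27 |
| gamma | 0.833 | 69 | 23 |
| gamma | 1.25 | 69 | 26 |
| gamma | 2.00 | 73 | 27 |
| gamma | 3.00 | 69 | 27 |

(standard deviation of a reading: 2 percentage points)

- in a conversion other conformer counts as not yet reacted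
- the share counts what is present at the end, not what went on to other products

- the flask with the highest share of target in all that became target or isomer of the product ("all alike" if they lie within 1.5 percentage points) (Friday's / Monday's / Sunday's / all alike)
- share of target in all that became target or isomer of the product, Friday's
- share of target in all that became target or isomer of the product, Monday's
- share of target in all that became target or isomer of the product, Sunday's

- The split fails on the earlier runs. From 1.67 d on, the epsilon readings stand level and give a share of 61.3%, less than its split of 66.7%. From 0.833 d on, the gamma readings give 73.1%, less than its split of 88.9%.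
- So the first answer goes back in with a correction. The leak is the fraction of the split that did not end as target, one minus share over split. As readings, it is 8.02% in epsilon and 17.8% in gamma.
- The new flasks hold twice the c(substrate) of epsilon and half that of gamma, with the same c(other conformer), so they stand midway on a ratio scale. The geometric mean then gives 11.9%, the estimated leak at this charge, and the second round gives a share of 70.5%.
- The weak link is that mean: epsilon and gamma also differ in temperature, 20 °C against 31 °C, and two runs leave the two settings unparted. The arithmetic mean gives 69.7%, a gap smaller than the margin, but the temperature stays an open risk.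
- The 4.0 d allowed is longer than the 1.67 d after which the epsilon readings stand level, though Monday's flask, at 15 °C, is colder than epsilon. With temperature left out of it, this reckoning commits to about 70.5% in each flask, alike within 1.5 percentage points.
- The forecast named Friday's, with 75%, 57% and 74.8% for Friday's, Monday's and Sunday's, on the ground “I therefore attribute the difference mainly to temperature”, and so it parts the flasks where this reckoning does not.
- The simulation gives 69.8% for Friday's, 70.1% for Monday's and 70.4% for Sunday's, so the answer is all alike.

    substrate ⇌ other conformer (K = 0.0975, k = 0.00276 min⁻¹, Ea = 92.0 kJ mol⁻¹, ΔH = −40.0 kJ mol⁻¹)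
    substrate + catalyst → catalyst + target (k = 10.6 M⁻¹ min⁻¹, Ea = 38.0 kJ mol⁻¹)
    catalyst + other conformer → catalyst + isomer of the product (k = 54.1 M⁻¹ min⁻¹, Ea = 52.0 kJ mol⁻¹)
    target → over-reaction product (k = 1.38 × 10⁻⁶ min⁻¹, Ea = 110 kJ mol⁻¹)
    other conformer ⇌ dormant form (K = 9.69, k = 0.00260 min⁻¹, Ea = 107 kJ mol⁻¹, ΔH = −86.0 kJ mol⁻¹)
    (constants at 35 °C)

- Friday's share corresponds to a leak of 12.8%, beside the 11.9% carried. In Friday's flask at 4.00 d, the step to target used substrate at 0.84 times the forward rate of its turning into other conformer. In Friday's flask, substrate and other conformer relax by that turning alone, both ways together, with a half-life of 0.372 h, far shorter than the 4.0 d allowed. The neighbour like Friday's kept at 50 °C has a share of 75.5%, a leak of 5.63%.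

The numbers in the tables were generated by integration on assumed constants; scatter was added.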